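**Retrosynthetic overview**

- Numbering: carbocycle C1 (furanone C=O), C2=C3, C4(C15H2OH)=C5, C6 (lactone O), C7, C8 (crotonate O), C9H2, C10 (CH3, O-bridge to C3); lactone carbons C11(=C13H2) and C12. The route rests on C6: an allylic carbinol carbon in the ten-membered ring, bonded to the Z-configured alkene carbon C5 and bearing the lactone oxygen, so C5–C6 is the seam of a vinylmetal/aldehyde union.
- End game: C15–OH, C8 crotonate, C11=C13 and the lactone O–C12 bond are peeled back to a ten-membered C6 alcohol carrying a C12 tert-butyl ester.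
- Key disconnection C5–C6: CrCl2/NiCl2 coupling of a Z C5 vinyl iodide, sitting on a preformed furanone (ring O, C10, C1, C2, C3), with a C6 aldehyde.
- Precursor: furanone from a C10-hydroxy C1≡C2–C3(=O) ynone (gold); C2–C3 from an acetylide and a Z β-iodoenal; C7/C8 by an Evans syn aldol of a succinate imide; C10 from (S)-2-methylglycidol.
- Ring order: furanone, then the ten-membered carbocycle, then the γ-lactone.

Key step: step 19

Assumption: C3 is carried as a mixture of carbinol epimers from step 9 to step 16, and C11 of the Mannich base as a mixture of epimers; both centres become sp2, so neither matters. Monomeric formaldehyde is taken from cracked paraformaldehyde.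

Design remark: the furanone is built after the hydride step because LiBH4 would attack its ketone. The iodoacrylate unit is joined as an aldehyde to an acetylide because ester enolates would substitute its vinylogous acyl iodide. C12 is a tert-butyl ester so that the γ-hydroxy ester stages (C8–OH, later C6H2–OH) cannot lactonise early.

**Route**

Step 1
Reactants: 1 (S)-2-methylglycidol; 2 vinylmagnesium bromide
Product: 3 (R)-2-methylpent-4-ene-1,2-diol
Conditions: 2 (3 equiv), CuI (10 mol%), THF, −30 → 0 °C; aq. NH4Cl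
Reagents that add atoms: none
Why: Copper-catalysed Grignard opening of a 2,2-disubstituted epoxide occurs by SN2 attack at the unsubstituted CH2 carbon, so the quaternary carbinol centre (the future C10) is carried over unchanged from 1.

Step 2
Reactants: 3 (R)-2-methylpent-4-ene-1,2-diol
Product: 4 (R)-2-methyl-1,2-bis(triethylsilyloxy)pent-4-ene
Conditions: Et3SiOTf (2.5 equiv), 2,6-lutidine, CH2Cl2, −78 → 0 °C
Reagents that add atoms: triethylsilyl trifluoromethanesulfonate, CC[Si](CC)(CC)OS(=O)(=O)C(F)(F)F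
Why: The silyl triflate with a hindered pyridine base silylates the primary and also the tertiary hydroxyl (exhaustive silyl ether formation), no stereocentre being touched.

Step 3
Reactants: 4 (R)-2-methyl-1,2-bis(triethylsilyloxy)pent-4-ene
Product: 5 (R)-2-methyl-2-(triethylsilyloxy)pent-4-enal
Conditions: (COCl)2, DMSO, CH2Cl2, −78 → −35 °C; Et3N, → 0 °C
Reagents that add atoms: none
Why: Under Swern conditions a primary triethylsilyl ether is oxidised directly to the aldehyde (oxidative desilylation) while the hindered tertiary silyl ether stays, and the quaternary α-carbon cannot epimerise.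

Step 4
Reactants: 5 (R)-2-methyl-2-(triethylsilyloxy)pent-4-enal
Product: 6 (R)-3-methyl-3-(triethylsilyloxy)hex-5-en-1-yne
Conditions: dimethyl (1-diazo-2-oxopropyl)phosphonate, K2CO3, MeOH, 0 °C → rt
Reagents that add atoms: dimethyl (1-diazo-2-oxopropyl)phosphonate, CC(=O)C(=[N+]=[N-])P(=O)(OC)OC
Why: Seyferth–Gilbert homologation in its Ohira–Bestmann form converts the non-enolisable aldehyde into the terminal alkyne (C1≡C2) under carbonate conditions that a tertiary triethylsilyl ether tolerates.

Step 5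
Reactants: 7 ethyl propiolate; 8 formaldehyde
Product: 10 ethyl (Z)-2-(hydroxymethyl)-3-iodoprop-2-enoate, via iodomagnesium iodoallenolate 9 (not isolated)
Conditions: MgI2 (1.2 equiv), CH2Cl2, 0 °C; aq. NH4Cl
Reagents that add atoms: magnesium iodide, [Mg+2].[I-].[I-]
Why: β-Iodo Morita–Baylis–Hillman reaction: iodide adds to the Mg-activated propiolate and allenolate 9 is hydroxymethylated by formaldehyde on the side away from iodine, which leaves iodine cis to the ester, i.e. the Z alkene that becomes C4=C5.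

Step 6
Reactants: 10 ethyl (Z)-2-(hydroxymethyl)-3-iodoprop-2-enoate
Product: 11 ethyl (Z)-2-[(tert-butyldiphenylsilyl)oxymethyl]-3-iodoprop-2-enoate
Conditions: t-BuPh2SiCl, imidazole, CH2Cl2, 0 °C → rt
Reagents that add atoms: tert-butyl(chloro)diphenylsilane, CC(C)(C)[Si](Cl)(c1ccccc1)c1ccccc1
Why: Standard silylation of the primary allylic alcohol (silyl chloride/imidazole) installs the C15 protecting group that must outlast all later steps.

Step 7
Reactants: 11 ethyl (Z)-2-[(tert-butyldiphenylsilyl)oxymethyl]-3-iodoprop-2-enoate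
Product: 12 (E)-2-[(tert-butyldiphenylsilyl)oxymethyl]-3-iodoprop-2-en-1-ol
Conditions: iBu2AlH (2.2 equiv), CH2Cl2, −78 °C; aq. sodium potassium tartrate
Reagents that add atoms: none
Why: iBu2AlH reduces the conjugated ester by 1,2-hydride delivery to the allylic alcohol at −78 °C without touching the vinyl iodide or its geometry (the descriptor changes to E only because the priorities change).

Step 8
Reactants: 12 (E)-2-[(tert-butyldiphenylsilyl)oxymethyl]-3-iodoprop-2-en-1-ol
Product: 13 (Z)-2-[(tert-butyldiphenylsilyl)oxymethyl]-3-iodoprop-2-enal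
Conditions: MnO2, CH2Cl2, rt, dark; used at once
Reagents that add atoms: none
Why: MnO2 oxidises the allylic alcohol to the enal under neutral conditions (allylic oxidation), and light is excluded to keep the Z β-iodoenal from isomerising.

Step 9
Reactants: 6 (R)-3-methyl-3-(triethylsilyloxy)hex-5-en-1-yne; 13 (Z)-2-[(tert-butyldiphenylsilyl)oxymethyl]-3-iodoprop-2-enal
Product: 16 bis(triethylsilyl) iodo-dienyne (10R; C3 epimers), via lithium acetylide 14 (not isolated), via lithium C3 alkoxide 15 (not isolated)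
Conditions: n-BuLi (1.05 equiv), THF, −78 °C; 13, −78 °C; Et3SiCl, −78 → 0 °C
Reagents that add atoms: chlorotriethylsilane, CC[Si](Cl)(CC)CC
Why: Lithium acetylide 14 adds 1,2 to the enal carbonyl (alkynylation of an aldehyde, forming C2–C3) faster than it can substitute the vinyl iodide at −78 °C, and alkoxide 15 is silylated in the same flask; the C3 centre arises without control and is erased in step 16.

Step 10
Reactants: 16 bis(triethylsilyl) iodo-dienyne
Product: 18 C8 aldehyde (10R; C3 epimers), via terminal 1,2-diol 17 (not isolated)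
Conditions: OsO4 (2 mol%), NaIO4 (4 equiv), 2,6-lutidine, dioxane/H2O (3:1), rt
Reagents that add atoms: osmium tetroxide, O=[Os](=O)(=O)=O; sodium periodate, [Na+].[O-]I(=O)(=O)=O
Why: Johnson–Lemieux cleavage: OsO4 dihydroxylates the unhindered, electron-richest terminal alkene in preference to the iodine-bearing trisubstituted alkene and the alkyne, and periodate cleaves diol 17 to the C8 aldehyde.

Step 11
Reactants: 19 (S)-4-benzyloxazolidin-2-one; 20 4-tert-butoxy-4-oxobutanoic acid
Product: 22 tert-butyl 4-[(4S)-4-benzyl-2-oxooxazolidin-3-yl]-4-oxobutanoate, via mixed pivalic anhydride 21 (not isolated)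
Conditions: 20, t-BuCOCl, Et3N, THF, −20 °C; 19, LiCl, → rt
Reagents that add atoms: none
Why: N-Acylation of the oxazolidinone through mixed pivalic anhydride 21 (LiCl-assisted) gives the succinate imide whose distal carboxyl is masked as a tert-butyl ester.

Step 12
Reactants: 22 tert-butyl 4-[(4S)-4-benzyl-2-oxooxazolidin-3-yl]-4-oxobutanoate; 18 C8 aldehyde
Product: 24 syn aldol adduct (7S,8R,10R; C3 epimers), via Z dibutylboron enolate 23 (not isolated)
Conditions: Bu2BOTf, iPr2NEt, CH2Cl2, 0 °C; 18, −78 → 0 °C; pH 7 buffer, MeOH, H2O2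
Reagents that add atoms: none
Why: Evans syn aldol: Z boron enolate 23, formed only at the imide α-carbon, reacts through a chair-like Zimmerman–Traxler transition state on the face away from the benzyl group, which sets C7 (S) and C8 (R) by auxiliary control regardless of the remote C10 centre and the C3 epimers.

Step 13
Reactants: 24 syn aldol adduct
Product: 25 C8 tert-butyldimethylsilyl ether (7S,8R,10R)
Conditions: t-BuMe2SiOTf, 2,6-lutidine, CH2Cl2, −78 → −20 °C
Reagents that add atoms: tert-butyldimethylsilyl trifluoromethanesulfonate, CC(C)(C)[Si](C)(C)OS(=O)(=O)C(F)(F)F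
Why: Silyl triflate/2,6-lutidine silylates the hindered secondary C8 hydroxyl at low temperature, blocking retro-aldol and closure onto the C12 ester.

Step 14
Reactants: 25 C8 tert-butyldimethylsilyl ether
Product: 26 C6 primary alcohol (7R,8R,10R)
Conditions: LiBH4 (2 equiv), MeOH (2 equiv), THF, 0 °C
Reagents that add atoms: none
Why: LiBH4 reduces the activated exocyclic imide carbonyl to the C6 primary alcohol (reductive removal of the auxiliary) while the tert-butyl ester, alkyne, vinyl iodide and silyl ethers are inert, and the bulky tert-butyl ester keeps the new γ-hydroxy ester from lactonising.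

Step 15
Reactants: 26 C6 primary alcohol
Product: 27 C3,C6,C10-triol (7R,8R,10R)
Conditions: HF·pyridine, pyridine, THF, 0 °C
Reagents that add atoms: none
Why: Pyridine-buffered HF·pyridine removes both triethylsilyl ethers much faster than the secondary tert-butyldimethylsilyl and primary tert-butyldiphenylsilyl ethers (selective desilylation).

Step 16
Reactants: 27 C3,C6,C10-triol
Product: 28 C3 ynone diol (7R,8R,10R)
Conditions: MnO2, CH2Cl2, rt
Reagents that add atoms: none
Why: MnO2 oxidises only the doubly activated (allylic and propargylic) C3 carbinol, so the saturated primary C6 hydroxyl and the tertiary C10 hydroxyl survive and both C3 epimers converge on one ynone.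

Step 17
Reactants: 28 C3 ynone diol
Product: 30 iodovinyl furanone alcohol (7R,8R,10R), via C1/C3 diketone 29 (not isolated)
Conditions: (4-CF3C6H4)3PAuCl (5 mol%), AgOTf (5 mol%), H2O (2 equiv), toluene, rt
Reagents that add atoms: water, O
Why: Gold-catalysed cyclisation of a γ-hydroxy ynone: the cationic gold phosphine complex activates C1≡C2 for addition of water at C1, the C10 hydroxyl of diketone 29 then adds to the C3 carbonyl and loss of water gives the 3(2H)-furanone, the vinyl iodide and C10 being untouched.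

Step 18
Reactants: 30 iodovinyl furanone alcohol
Product: 31 iodovinyl furanone C6 aldehyde (7S,8R,10R)
Conditions: Dess–Martin periodinane, NaHCO3, CH2Cl2, 0 °C → rt; used crude
Reagents that add atoms: none
Why: Dess–Martin oxidation of the only remaining free (primary) hydroxyl gives the C6 aldehyde under buffered, non-epimerising conditions, and the aldehyde is used at once.

Step 19
Reactants: 31 iodovinyl furanone C6 aldehyde
Product: 33 ten-membered C6 allylic alcohol (6S,7R,8R,10R), via C5 vinylchromium dichloride 32 (not isolated)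
Conditions: CrCl2 (15 equiv), NiCl2 (0.1 equiv), degassed DMSO, rt, 31 added slowly to a final 0.003 M; aq. NH4Cl
Reagents that add atoms: none
Why: Nozaki–Hiyama–Kishi reaction: zerovalent nickel, formed from NiCl2 by divalent chromium, inserts into the C5–I bond with retention of the Z geometry and passes the vinyl group to trivalent chromium, giving vinylchromium 32, whose carbon–chromium bond adds to the C6 aldehyde. The closest known reaction type is the chromium/nickel-mediated cyclisation of vinyl iodides onto aldehydes that is used to close medium and large rings. The ten-membered carbocycle C1–C10 is closed in a 10-exo-trig mode (aldehyde oxygen outside the new ring), with the furanone and its quaternary C10 acting as a rigid turn that holds C5 and C6 within reach under high dilution. The new C6 stereocentre is set by the adjacent C7 centre: Felkin–Anh-type attack anti to the C8 branch, which is also the ring-forming trajectory, should place the C6 oxygen syn to the C11 methylene, i.e. the 6S alcohol needed for the trans-fused lactone. The step needs chemoselectivity for the aldehyde over the C1 ketone and the tert-butyl ester and retention of alkene geometry; the low basicity and aldehyde preference of the organochromium species, the vinylogous-ester character of C1 and the configurational stability of vinylnickel and vinylchromium intermediates secure this.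

Step 20
Reactants: 33 ten-membered C6 allylic alcohol
Product: 35 6,12-lactone (6S,7R,8R,10R), via C12 hydroxy acid 34 (not isolated)
Conditions: CF3CO2H/CH2Cl2 (1:5), 0 °C
Reagents that add atoms: none
Why: Acidolysis of the tert-butyl ester gives acid 34, whose carboxyl is attacked by the neighbouring C6 hydroxyl (five-membered lactonisation by acyl substitution, hence retention at C6), and the secondary tert-butyldimethylsilyl and primary tert-butyldiphenylsilyl ethers should tolerate brief cold CF3CO2H.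

Step 21
Reactants: 35 6,12-lactone
Product: 37 C11 (dimethylamino)methyl lactone (C11 epimers), via lithium lactone enolate 36 (not isolated)
Conditions: LiN(iPr)2 (1.3 equiv), THF, −78 °C; CH2=NMe2+ I−, −78 → 0 °C
Reagents that add atoms: N,N-dimethylmethyleneiminium iodide (Eschenmoser's salt), C=[N+](C)C.[I-]
Why: The lactone C11 methylene is the only enolisable position (the C1 ketone has no α-hydrogen), so kinetic deprotonation gives enolate 36, which is aminomethylated by the iminium salt (Mannich reaction); the new C11 centre is of no consequence.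

Step 22
Reactants: 37 C11 (dimethylamino)methyl lactone
Product: 39 α-methylene lactone (6S,7R,8R,10R), via trimethylammonium iodide 38 (not isolated)
Conditions: MeI, THF, rt; then aq. NaHCO3, CH2Cl2, rt
Reagents that add atoms: none
Why: N-Methylation gives ammonium salt 38 and mild base then expels trimethylamine by β-elimination (Hofmann-type), creating the exocyclic C11=C13 alkene.

Step 23
Reactants: 39 α-methylene lactone
Product: 40 C8 alcohol (6S,7S,8R,10R)
Conditions: HF·pyridine, pyridine, THF, 0 °C → rt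
Reagents that add atoms: none
Why: Acidic fluoride cleaves the secondary tert-butyldimethylsilyl ether considerably faster than the primary tert-butyldiphenylsilyl ether (selective desilylation), freeing only the C8 hydroxyl.

Step 24
Reactants: 40 C8 alcohol
Product: 41 C8 (E)-but-2-enoate (6S,7S,8R,10R)
Conditions: (E)-but-2-enoic anhydride, DMAP, pyridine, CH2Cl2, 0 °C → rt
Reagents that add atoms: (E)-but-2-enoic anhydride, C/C=C/C(=O)OC(=O)/C=C/C
Why: DMAP-catalysed acylation of the single free hydroxyl with the anhydride gives the E crotonate with retention at C8 and without the deconjugation that a ketene-forming acid chloride could cause.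

Step 25
Reactants: 41 C8 (E)-but-2-enoate
Product: 42 CNP0225232.1 (6S,7S,8R,10R)
Conditions: Bu4NF, AcOH (1:1), THF, 0 °C → rt
Reagents that add atoms: none
Why: Acetic acid-buffered fluoride removes the primary allylic silyl ether while the crotonate, the α-methylene lactone and the furanone are left alone, which gives the target.

**Compound list**

1 | (S)-2-methylglycidol, (2S)-(2-methyloxiran-2-yl)methanol | OC[C@@]1(C)CO1 | starting material
2 | vinylmagnesium bromide | C=C[Mg]Br | starting material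
3 | (R)-2-methylpent-4-ene-1,2-diol | OC[C@@](O)(C)CC=C | intermediate
4 | (R)-2-methyl-1,2-bis(triethylsilyloxy)pent-4-ene | CC[Si](CC)(CC)OC[C@@](O[Si](CC)(CC)CC)(C)CC=C | intermediate
5 | (R)-2-methyl-2-(triethylsilyloxy)pent-4-enal | O=C[C@@](O[Si](CC)(CC)CC)(C)CC=C | intermediate
6 | (R)-3-methyl-3-(triethylsilyloxy)hex-5-en-1-yne | C#C[C@@](O[Si](CC)(CC)CC)(C)CC=C | intermediate
7 | ethyl propiolate | C#CC(=O)OCC | starting material
8 | formaldehyde (monomer from paraformaldehyde) | C=O | starting material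
9 | iodomagnesium 1-ethoxy-3-iodopropa-1,2-dien-1-olate (iodoallenolate) | IC=C=C(O[Mg]I)OCC | intermediate (not isolated)
10 | ethyl (Z)-2-(hydroxymethyl)-3-iodoprop-2-enoate | I/C=C(/CO)C(=O)OCC | intermediate
11 | ethyl (Z)-2-[(tert-butyldiphenylsilyl)oxymethyl]-3-iodoprop-2-enoate | I/C=C(/CO[Si](c1ccccc1)(c1ccccc1)C(C)(C)C)C(=O)OCC | intermediate
12 | (E)-2-[(tert-butyldiphenylsilyl)oxymethyl]-3-iodoprop-2-en-1-ol | I/C=C(/CO[Si](c1ccccc1)(c1ccccc1)C(C)(C)C)CO | intermediate
13 | (Z)-2-[(tert-butyldiphenylsilyl)oxymethyl]-3-iodoprop-2-enal | I/C=C(/CO[Si](c1ccccc1)(c1ccccc1)C(C)(C)C)C=O | intermediate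
14 | lithium acetylide of 6 | [Li]C#C[C@@](O[Si](CC)(CC)CC)(C)CC=C | intermediate (not isolated)
15 | lithium C3 alkoxide of the acetylide/enal adduct (10R; C3 epimers) | C=CC[C@@](C)(O[Si](CC)(CC)CC)C#CC(O[Li])/C(CO[Si](c1ccccc1)(c1ccccc1)C(C)(C)C)=C\I | intermediate (not isolated)
16 | (1Z,6R)-1-iodo-6-methyl-2-[(tert-butyldiphenylsilyl)oxymethyl]-3,6-bis(triethylsilyloxy)nona-1,8-dien-4-yne, C3 epimers (chain C5=C4(C15)–C3–C2≡C1–C10–C9–CH=CH2) | C=CC[C@@](C)(O[Si](CC)(CC)CC)C#CC(O[Si](CC)(CC)CC)/C(CO[Si](c1ccccc1)(c1ccccc1)C(C)(C)C)=C\I | intermediate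
17 | 8,9-diol of 16 (terminal alkene dihydroxylated) | OCC(O)C[C@@](C)(O[Si](CC)(CC)CC)C#CC(O[Si](CC)(CC)CC)/C(CO[Si](c1ccccc1)(c1ccccc1)C(C)(C)C)=C\I | intermediate (not isolated)
18 | (3R,7Z)-8-iodo-3-methyl-7-[(tert-butyldiphenylsilyl)oxymethyl]-3,6-bis(triethylsilyloxy)oct-7-en-4-ynal (C8 aldehyde; C3 epimers) | O=CC[C@@](C)(O[Si](CC)(CC)CC)C#CC(O[Si](CC)(CC)CC)/C(CO[Si](c1ccccc1)(c1ccccc1)C(C)(C)C)=C\I | intermediate
19 | (S)-4-benzyloxazolidin-2-one | O=C1N[C@@H](Cc2ccccc2)CO1 | starting material
20 | 4-tert-butoxy-4-oxobutanoic acid (mono-tert-butyl succinate) | OC(=O)CCC(=O)OC(C)(C)C | starting material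
21 | mixed anhydride of 20 with pivalic acid | CC(C)(C)C(=O)OC(=O)CCC(=O)OC(C)(C)C | intermediate (not isolated)
22 | tert-butyl 4-[(4S)-4-benzyl-2-oxooxazolidin-3-yl]-4-oxobutanoate | O=C1OC[C@H](Cc2ccccc2)N1C(=O)CCC(=O)OC(C)(C)C | intermediate
23 | Z dibutylboron enolate of 22 | CCCCB(CCCC)O/C(=C\CC(=O)OC(C)(C)C)N1[C@@H](Cc2ccccc2)COC1=O | intermediate (not isolated)
24 | syn aldol adduct: (4S)-4-benzyloxazolidin-2-one N-acylated by the chain C6(=O)–C7H(CH2CO2tBu)–C8H(OH)–C9H2–C10(CH3)(OSiEt3)–C1≡C2–C3H(OSiEt3)–C4(CH2OSitBuPh2)=C5HI; 7S,8R,10R; C4=C5 Z; C3 epimers | O=C1OC[C@H](Cc2ccccc2)N1C(=O)[C@@H](CC(=O)OC(C)(C)C)[C@H](O)C[C@@](C)(O[Si](CC)(CC)CC)C#CC(O[Si](CC)(CC)CC)/C(CO[Si](c3ccccc3)(c3ccccc3)C(C)(C)C)=C\I | intermediate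
25 | C8 tert-butyldimethylsilyl ether of 24; 7S,8R,10R | O=C1OC[C@H](Cc2ccccc2)N1C(=O)[C@@H](CC(=O)OC(C)(C)C)[C@H](O[Si](C)(C)C(C)(C)C)C[C@@](C)(O[Si](CC)(CC)CC)C#CC(O[Si](CC)(CC)CC)/C(CO[Si](c3ccccc3)(c3ccccc3)C(C)(C)C)=C\I | intermediate
26 | C6 primary alcohol: HOC6H2–C7H(CH2CO2tBu)–C8H(OSitBuMe2)–C9H2–C10(CH3)(OSiEt3)–C1≡C2–C3H(OSiEt3)–C4(CH2OSitBuPh2)=C5HI; 7R,8R,10R; Z; C3 epimers | OC[C@@H](CC(=O)OC(C)(C)C)[C@H](O[Si](C)(C)C(C)(C)C)C[C@@](C)(O[Si](CC)(CC)CC)C#CC(O[Si](CC)(CC)CC)/C(CO[Si](c1ccccc1)(c1ccccc1)C(C)(C)C)=C\I | intermediate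
27 | C3,C6,C10-triol (both triethylsilyl groups of 26 removed); 7R,8R,10R; C3 epimers | OC[C@@H](CC(=O)OC(C)(C)C)[C@H](O[Si](C)(C)C(C)(C)C)C[C@@](C)(O)C#CC(O)/C(CO[Si](c1ccccc1)(c1ccccc1)C(C)(C)C)=C\I | intermediate
28 | C3 ynone with free C6 and C10 hydroxyls, C10(OH)–C1≡C2–C3(=O)–C4(CH2OSitBuPh2)=C5HI; 7R,8R,10R; Z | OC[C@@H](CC(=O)OC(C)(C)C)[C@H](O[Si](C)(C)C(C)(C)C)C[C@@](C)(O)C#CC(=O)/C(CO[Si](c1ccccc1)(c1ccccc1)C(C)(C)C)=C\I | intermediate
29 | C1,C3-diketone with C10–OH (hydrate of ynone 28) | OC[C@@H](CC(=O)OC(C)(C)C)[C@H](O[Si](C)(C)C(C)(C)C)C[C@@](C)(O)C(=O)CC(=O)/C(CO[Si](c1ccccc1)(c1ccccc1)C(C)(C)C)=C\I | intermediate (not isolated)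
30 | furanone alcohol: 2-methyl-3(2H)-furanone bearing at C5 (= C3 of the skeleton) the (Z)-2-iodo-1-[(tert-butyldiphenylsilyl)oxymethyl]vinyl group and at C2 (= C10) the chain C9H2–C8H(OSitBuMe2)–C7H(CH2CO2tBu)–C6H2OH; 7R,8R,10R | OC[C@@H](CC(=O)OC(C)(C)C)[C@H](O[Si](C)(C)C(C)(C)C)C[C@@]1(C)OC(/C(CO[Si](c2ccccc2)(c2ccccc2)C(C)(C)C)=C\I)=CC1=O | intermediate
31 | furanone C6 aldehyde (30 with C6H=O); 7S,8R,10R | O=C[C@@H](CC(=O)OC(C)(C)C)[C@H](O[Si](C)(C)C(C)(C)C)C[C@@]1(C)OC(/C(CO[Si](c2ccccc2)(c2ccccc2)C(C)(C)C)=C\I)=CC1=O | intermediate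
32 | C5 vinylchromium dichloride of 31 (iodine replaced by CrCl2, Z retained) | O=C[C@@H](CC(=O)OC(C)(C)C)[C@H](O[Si](C)(C)C(C)(C)C)C[C@@]1(C)OC(/C(CO[Si](c2ccccc2)(c2ccccc2)C(C)(C)C)=C\[Cr](Cl)Cl)=CC1=O | intermediate (not isolated)
33 | ten-membered C6 allylic alcohol: furanone-bridged carbocycle C1–C10 with 6-OH, 7-CH2CO2tBu, 8-OSitBuMe2, 15-OSitBuPh2; 6S,7R,8R,10R; C4=C5 Z | O[C@H]2/C=C(/CO[Si](c4ccccc4)(c4ccccc4)C(C)(C)C)C3=CC(=O)[C@@](C)(C[C@@H](O[Si](C)(C)C(C)(C)C)[C@@H]2CC(=O)OC(C)(C)C)O3 | intermediate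
34 | C12 carboxylic acid of 33 | O[C@H]2/C=C(/CO[Si](c4ccccc4)(c4ccccc4)C(C)(C)C)C3=CC(=O)[C@@](C)(C[C@@H](O[Si](C)(C)C(C)(C)C)[C@@H]2CC(=O)O)O3 | intermediate (not isolated)
35 | 6,12-lactone (trans-fused γ-butyrolactone, C11H2) with 8-OSitBuMe2 and 15-OSitBuPh2; 6S,7R,8R,10R | C1C(=O)O[C@H]2/C=C(/CO[Si](c4ccccc4)(c4ccccc4)C(C)(C)C)C3=CC(=O)[C@@](C)(C[C@@H](O[Si](C)(C)C(C)(C)C)[C@H]12)O3 | intermediate
36 | lithium enolate of lactone 35 (C11=C12–OLi) | C1=C(O[Li])O[C@H]2/C=C(/CO[Si](c4ccccc4)(c4ccccc4)C(C)(C)C)C3=CC(=O)[C@@](C)(C[C@@H](O[Si](C)(C)C(C)(C)C)[C@H]12)O3 | intermediate (not isolated)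
37 | C11 (dimethylamino)methyl lactone, C11 epimers | CN(C)CC1C(=O)O[C@H]2/C=C(/CO[Si](c4ccccc4)(c4ccccc4)C(C)(C)C)C3=CC(=O)[C@@](C)(C[C@@H](O[Si](C)(C)C(C)(C)C)[C@H]12)O3 | intermediate
38 | C13 trimethylammonium iodide of 37 | C[N+](C)(C)CC1C(=O)O[C@H]2/C=C(/CO[Si](c4ccccc4)(c4ccccc4)C(C)(C)C)C3=CC(=O)[C@@](C)(C[C@@H](O[Si](C)(C)C(C)(C)C)[C@H]12)O3.[I-] | intermediate (not isolated)
39 | α-methylene lactone (C11=C13H2) with 8-OSitBuMe2 and 15-OSitBuPh2; 6S,7R,8R,10R | C=C1C(=O)O[C@H]2/C=C(/CO[Si](c4ccccc4)(c4ccccc4)C(C)(C)C)C3=CC(=O)[C@@](C)(C[C@@H](O[Si](C)(C)C(C)(C)C)[C@H]12)O3 | intermediate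
40 | C8 alcohol (15-OSitBuPh2 retained); 6S,7S,8R,10R | C=C1C(=O)O[C@H]2/C=C(/CO[Si](c4ccccc4)(c4ccccc4)C(C)(C)C)C3=CC(=O)[C@@](C)(C[C@@H](O)[C@H]12)O3 | intermediate
41 | C8 (E)-but-2-enoate with 15-OSitBuPh2; 6S,7S,8R,10R | C=C1C(=O)O[C@H]2/C=C(/CO[Si](c4ccccc4)(c4ccccc4)C(C)(C)C)C3=CC(=O)[C@@](C)(C[C@@H](OC(=O)/C=C/C)[C@H]12)O3 | intermediate
42 | CNP0225232.1; 6S,7S,8R,10R; C4=C5 Z | C=C1C(=O)O[C@H]2/C=C(/CO)C3=CC(=O)[C@@](C)(C[C@@H](OC(=O)/C=C/C)[C@H]12)O3 | target

**Step count**

Total steps: 25. Longest linear sequence: 20 steps (steps 1–4, 9, 10 and 12–25; the branch from 7 through steps 5–8 is equally long).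

**Steps most likely to fail**

Step 19. The aldehyde may be attacked from the other face, so that the 6R carbinol predominates, and intermolecular coupling can compete if the addition is too fast. The fallback sets out from 31: if its cyclisation under the step 19 conditions delivers mainly the C6 epimer of 33 F1, this alcohol is inverted by a Mitsunobu reaction with chloroacetic acid (PPh3, diisopropyl azodicarboxylate, toluene, 0 °C) to the 6S chloroacetate F2. The chloroacetate is then removed with thiourea and NaHCO3 in EtOH, which returns the route to 33.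

Step 21. The lithium amide may deprotonate C6–H, which is vinylogous to the C1 ketone through C2=C3 and C4=C5, or add to the dienone, so that epimerisation or decomposition outruns C11 enolisation. The fallback sets out from 35: soft enolisation with Me3SiOTf and Et3N in CH2Cl2 at 0 °C gives the lactone trimethylsilyl ketene acetal F3. A Mukaiyama–Mannich reaction of this acetal with CH2=NMe2+ I− in CH2Cl2 rejoins the route at 37.

Step 17. The gold catalyst may be diverted, by addition of the C6 hydroxyl instead of water to the activated alkyne or by silyl ether loss from adventitious acid, so that the cyclisation stalls. The fallback sets out from 28: conjugate addition of Et2NH (1 equiv, THF, 0 °C) to the ynone at C1 gives the C1 diethylamino enone F4. Aqueous AcOH in THF then hydrolyses the enamine and cyclodehydrates the C10 hydroxyl onto C3, returning to 30.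

**Further compounds**

F1 | step 19 | C6 epimer of 33 (6R,7R,8R,10R) | O[C@@H]2/C=C(/CO[Si](c4ccccc4)(c4ccccc4)C(C)(C)C)C3=CC(=O)[C@@](C)(C[C@@H](O[Si](C)(C)C(C)(C)C)[C@@H]2CC(=O)OC(C)(C)C)O3
F2 | step 19 | 6S chloroacetate of 33 (6S,7R,8R,10R) | ClCC(=O)O[C@H]2/C=C(/CO[Si](c4ccccc4)(c4ccccc4)C(C)(C)C)C3=CC(=O)[C@@](C)(C[C@@H](O[Si](C)(C)C(C)(C)C)[C@@H]2CC(=O)OC(C)(C)C)O3
F3 | step 21 | trimethylsilyl ketene acetal of lactone 35 (C11=C12–OSiMe3) | C1=C(O[Si](C)(C)C)O[C@H]2/C=C(/CO[Si](c4ccccc4)(c4ccccc4)C(C)(C)C)C3=CC(=O)[C@@](C)(C[C@@H](O[Si](C)(C)C(C)(C)C)[C@H]12)O3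
F4 | step 17 | C1 diethylamino enone from ynone 28 (C10(OH)–C1(NEt2)=C2H–C3(=O)) | OC[C@@H](CC(=O)OC(C)(C)C)[C@H](O[Si](C)(C)C(C)(C)C)C[C@@](C)(O)C(N(CC)CC)=CC(=O)/C(CO[Si](c1ccccc1)(c1ccccc1)C(C)(C)C)=C\I
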